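## Retrosynthetic overview

1. The target comes from its O14-silyl ether. That ether comes from the 8α-carbinol of the complete tricycle by Mitsunobu inversion with isobutyric acid, so inversion and acylation are one operation.
2. Enabling feature: C8, the oxygen-bearing carbon of the ten-membered ring, is homoallylic to the exocyclic methylene (C8–C7–C11=C13), and C7 and C11 are atoms of the γ-lactone ring. Retro-SE2′ allylation across C7–C8 therefore opens the carbocycle to a 3-(bromomethyl)butenolide tethered through C6 to a β,γ-epoxy aldehyde (C8).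
3. The butenolide comes from ring-closing metathesis of the 2-(bromomethyl)acrylate of a 6S bis-allylic alcohol, itself made by catalytic asymmetric alkenylzinc addition to a Z-enal.
4. The oxirane comes from Sharpless epoxidation of a 2Z trisubstituted allylic alcohol. That alcohol comes from a β-oxido-ylide Wittig/hydroxymethylation of a nerol-derived aldehyde; nerol supplies C1–C6, C15 and the Z-C4=C5 alkene.
5. Order of ring formation: oxirane, then butenolide (γ-lactone), then the ten-membered carbocycle.

Key step: step 16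

Remark: positions are named with germacrane numbering. C1–C10 is the ten-membered ring (C1/C10 oxirane, C4=C5 alkene, C6 lactone O–CH, C7 ring fusion, C8 acyloxy carbon). C11=C13 is the methylene, C12 the lactone C=O, C14 the CH2OH and C15 the CH3.

## Route

Step 1
Reactants: 1 nerol
Product: 2 neryl TBS ether
Conditions: TBSCl, imidazole, CH2Cl2, 0 °C to rt
Reagents that add atoms: tert-butyldimethylsilyl chloride, CC(C)(C)[Si](C)(C)Cl
Why: Standard imidazole-promoted silylation of a primary alcohol; the ether removes the directing OH, deactivates the neighbouring C4=C5 alkene toward the peracid of step 2 and survives the organolithium chemistry of step 6, and no stereocentre is touched.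

Step 2
Reactants: 2 neryl TBS ether
Product: 3 6,7-epoxyneryl TBS ether (racemic at the oxirane CH)
Conditions: mCPBA (1 equiv), CH2Cl2, −20 to 0 °C
Reagents that add atoms: mCPBA, O=C(OO)c1cccc(Cl)c1
Why: Prilezhaev epoxidation is chemoselective for the electron-richer, unhindered isopropylidene alkene over the alkene bearing the allylic silyloxy group, and the new stereocentre does not matter because step 3 destroys it.

Step 3
Reactants: 3 6,7-epoxyneryl TBS ether
Product: 5 (4Z)-6-[(tert-butyldimethylsilyl)oxy]-4-methylhex-4-enal, via diol 4 (not isolated)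
Conditions: H5IO6, THF–Et2O, 0 °C
Reagents that add atoms: none
Why: Periodic acid hydrolyses the oxirane (water enters at the tertiary carbon) and cleaves diol 4 in the same flask (Malaprade glycol cleavage), which removes the isopropylidene carbons as acetone and leaves C1 as the aldehyde with the Z-alkene and the primary TBS ether intact.

Step 4
Reactants: 6 3-[(4-methoxybenzyl)oxy]propan-1-ol
Product: 7 1-[(3-iodopropoxy)methyl]-4-methoxybenzene
Conditions: I2, PPh3, imidazole, CH2Cl2, 0 °C
Reagents that add atoms: iodine, II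
Why: Appel-type (Garegg–Samuelsson) iodination of a primary alcohol under near-neutral conditions that the PMB ether tolerates.

Step 5
Reactants: 7 1-[(3-iodopropoxy)methyl]-4-methoxybenzene
Product: 8 {3-[(4-methoxybenzyl)oxy]propyl}triphenylphosphonium iodide
Conditions: PPh3, MeCN, reflux
Reagents that add atoms: triphenylphosphine, c1ccc(cc1)P(c1ccccc1)c1ccccc1
Why: SN2 quaternisation of triphenylphosphine by a primary iodide gives the Wittig salt that carries C10, C9 and C8.

Step 6
Reactants: 5 (4Z)-6-[(tert-butyldimethylsilyl)oxy]-4-methylhex-4-enal, 8 {3-[(4-methoxybenzyl)oxy]propyl}triphenylphosphonium iodide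
Product: 12 (2Z,6Z)-8-[(tert-butyldimethylsilyl)oxy]-2-{2-[(4-methoxybenzyl)oxy]ethyl}-6-methylocta-2,6-dien-1-ol, via ylide 9 (not isolated), via betaine 10 (not isolated), via beta-oxido ylide 11 (not isolated)
Conditions: 8, n-BuLi, THF, 0 °C; 5, −78 °C; n-BuLi, −78 to −25 °C; (CH2O)n, 0 °C to rt
Reagents that add atoms: formaldehyde (from paraformaldehyde), C=O
Why: Wittig reaction in its β-oxido ylide variant (Corey–Schlosser, SCOOPY): the lithium betaine 10 is deprotonated to 11, hydroxymethylated by formaldehyde and then loses Ph3PO through the original oxido group, a sequence known to place the new CH2OH cis to the aldehyde-derived chain, so it should give the 2Z alkene (C2 cis to C14, trans to C9) that the trans-oxirane requires.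

Step 7
Reactants: 12 (2Z,6Z)-allylic alcohol
Product: 13 [(2S,3R)-3-{(3Z)-5-[(tert-butyldimethylsilyl)oxy]-3-methylpent-3-en-1-yl}-2-{2-[(4-methoxybenzyl)oxy]ethyl}oxiran-2-yl]methanol
Conditions: Ti(OiPr)4 (20 mol %), L-(+)-DET (24 mol %), TBHP, 4 Å MS, CH2Cl2, −20 °C
Reagents that add atoms: tert-butyl hydroperoxide, CC(C)(C)OO
Why: Katsuki–Sharpless asymmetric epoxidation touches only the alkene of the titanium-bound free allylic alcohol, and with L-(+)-tartrate the oxygen is delivered to the face that makes the carbinol-bearing carbon 2S, which by syn addition to the 2Z alkene sets C10 (S) and C1 (R) together.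

Step 8
Reactants: 13 epoxy alcohol
Product: 14 O14-TBDPS ether of 13
Conditions: TBDPSCl, imidazole, CH2Cl2, 0 °C to rt
Reagents that add atoms: tert-butyldiphenylsilyl chloride, CC(C)(C)[Si](Cl)(c1ccccc1)c1ccccc1
Why: Chloride/imidazole silylation (no silyl triflate, so no Lewis-acid rearrangement of the epoxy alcohol) installs the acid-stable group that stays on O14 to the end.

Step 9
Reactants: 14 O14-TBDPS ether
Product: 15 (2Z)-5-[(2R,3S)-3-{[(tert-butyldiphenylsilyl)oxy]methyl}-3-{2-[(4-methoxybenzyl)oxy]ethyl}oxiran-2-yl]-3-methylpent-2-en-1-ol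
Conditions: PPTS (cat.), MeOH, 0 °C to rt
Reagents that add atoms: none
Why: Mild acid-catalysed methanolysis cleaves the unhindered primary allylic TBS ether far faster than the TBDPS ether, and the oxirane should survive because its tertiary carbon is inductively deactivated by the CH2OSi substituent.

Step 10
Reactants: 15 allylic alcohol
Product: 16 (2Z)-5-[(2R,3S)-3-{[(tert-butyldiphenylsilyl)oxy]methyl}-3-{2-[(4-methoxybenzyl)oxy]ethyl}oxiran-2-yl]-3-methylpent-2-enal
Conditions: Dess–Martin periodinane, NaHCO3, CH2Cl2, 0 °C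
Reagents that add atoms: none
Why: Buffered Dess–Martin oxidation gives the enal without acid or amine, so the Z geometry of C4=C5 should be kept.

Step 11
Reactants: 16 Z-enal, 17 hex-1-yne
Product: 21 (5E,7S,8Z)-9-methyl-11-[(2R,3S)-3-{[(tert-butyldiphenylsilyl)oxy]methyl}-3-{2-[(4-methoxybenzyl)oxy]ethyl}oxiran-2-yl]undeca-5,8-dien-7-ol, via alkenylborane 18 (not isolated), via alkenylzinc 19 (not isolated), via zinc alkoxide 20 (not isolated)
Conditions: 17, Cy2BH, toluene, 0 °C to rt; Et2Zn, −78 °C; (−)-MIB (5 mol %), 16, −20 to 0 °C; H2O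
Reagents that add atoms: none
Why: Oppolzer-type hydroboration/boron-to-zinc transmetalation followed by amino-alcohol-catalysed 1,2-addition of the alkenylzinc to the enal; the (−)-MIB–zinc complex should deliver the alkenyl group to the Si face and set C6 as S in this alcohol (the same spatial arrangement as 6R in the target) independently of the remote oxirane.

Step 12
Reactants: 21 bis-allylic alcohol, 22 2-(bromomethyl)acrylic acid
Product: 23 2-(bromomethyl)acrylate ester of 21
Conditions: DCC, DMAP (5 mol %), CH2Cl2, 0 °C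
Reagents that add atoms: none
Why: Steglich esterification acylates the only free hydroxyl with retention at C6, and the low DMAP loading and low temperature keep SN2′ attack on the allylic bromide in check.

Step 13
Reactants: 23 2-(bromomethyl)acrylate ester
Product: 24 (5R)-3-(bromomethyl)-5-{(1Z)-2-methyl-4-[(2R,3S)-3-{[(tert-butyldiphenylsilyl)oxy]methyl}-3-{2-[(4-methoxybenzyl)oxy]ethyl}oxiran-2-yl]but-1-en-1-yl}furan-2(5H)-one
Conditions: Hoveyda–Grubbs II (10 mol %), toluene (5 mM), 80 °C
Reagents that add atoms: none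
Why: Ring-closing metathesis to an α-substituted butenolide: ruthenium loads on the 1,2-disubstituted alkene, closes the five-membered ring onto the acrylate methylene with loss of hex-1-ene, and leaves the trisubstituted Z-alkene, the allylic bromide and C6 untouched.

Step 14
Reactants: 24 butenolide PMB ether
Product: 25 primary alcohol (C8–OH) of 24
Conditions: DDQ, CH2Cl2–pH 7 buffer, 0 °C
Reagents that add atoms: none
Why: Oxidative PMB cleavage is neutral and free of fluoride and base, so the allylic bromide, the epimerisable butenolide C6–H, the oxirane and the TBDPS ether should all persist.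

Step 15
Reactants: 25 primary alcohol
Product: 26 β,γ-epoxy aldehyde, {(2S,3R)-3-{(3Z)-4-[(2R)-4-(bromomethyl)-5-oxo-2,5-dihydrofuran-2-yl]-3-methylbut-3-en-1-yl}-2-{[(tert-butyldiphenylsilyl)oxy]methyl}oxiran-2-yl}acetaldehyde
Conditions: Dess–Martin periodinane, NaHCO3, CH2Cl2, 0 °C; used at once
Reagents that add atoms: none
Why: Buffered Dess–Martin oxidation gives the aldehyde without soluble base, which avoids E1cB opening of the β,γ-oxirane.

Step 16
Reactants: 26 β,γ-epoxy aldehyde
Product: 29 (1R,4Z,6R,7R,8S,10S)-14-[(tert-butyldiphenylsilyl)oxy]-1,10-epoxy-8-hydroxygermacra-4,11(13)-dien-12,6-olide (8α-carbinol), via allylchromium 27 (not isolated), via chromium alkoxide 28 (not isolated)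
Conditions: CrCl2 (10 equiv), 4 Å MS, THF–DMF, rt, syringe-pump addition of 26 (final ca. 1 mM); H2O
Reagents that add atoms: none
Why: Two one-electron transfers from Cr(II) convert the allylic bromide into the σ-allylchromium(III) species 27, whose metal binds the tethered aldehyde and transfers carbon through the γ-terminus C7 (SE2′) in a closed Zimmerman–Traxler array, so that the ring alkene C7=C11 moves out to C11=C13 and the α-methylene lactone, the C7–C8 bond and the C8 oxygen appear together. The closest known reaction types are the Cr(II)- or Zn-mediated 2-(alkoxycarbonyl)allylation of aldehydes with 3-(bromomethyl)furan-2(5H)-ones and Nozaki–Hiyama–Kishi allylation macrocyclisations to ten-membered germacranolide rings. One ring is closed, the ten-membered carbocycle, by 10-exo-trig attack of C7 on the aldehyde carbon C8 under high dilution, helped by three rigid elements already in the chain (Z-C4=C5, trans-oxirane, planar butenolide). C7 is controlled by the resident C6 stereocentre: with H6 eclipsing the Z-alkene (A1,3 strain) the chain leaves C6 on one face of the butenolide and can reach C7 without an eclipsed C5–C6–C7–C8 arrangement only over the opposite face, which gives the trans-fused lactone (7R). C8 is controlled by the allylmetal geometry, which the five-membered ring locks as the E-type γ-substituted reagent, so the chair with C9 equatorial should give the anti (7R,8S) carbinol, whereas the axial alternative would force the almost fully extended tether across H6. The step needs attack on the aldehyde only, γ- rather than α-coupling and no 1,4-elimination; these are secured in turn by the non-basic, aldehyde-selective allylchromium (lactone, oxirane and silyl ether are inert to it), by the six-membered transition state (α-attack would need a twelve-membered ring), and by the C6–O bond lying in the nodal plane of the allyl π system.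

Step 17
Reactants: 29 8α-carbinol, 30 isobutyric acid
Product: 32 O14-TBDPS ether of the target (8R isobutyrate), via oxyphosphonium salt 31 (not isolated)
Conditions: PPh3, DIAD (premixed), 30, toluene, 0 °C to rt
Reagents that add atoms: none
Why: Mitsunobu esterification displaces the oxyphosphonium group of 31 by isobutyrate in an SN2 process, which inverts C8 from S to R and installs the ester in the same operation, and premixing the phosphine with DIAD limits its conjugate addition to the α-methylene lactone.

Step 18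
Reactants: 32 O14-TBDPS ether of the target
Product: 33 target, (1R,4Z,6R,7R,8R,10S)-1,10-epoxy-14-hydroxy-8-(isobutyryloxy)germacra-4,11(13)-dien-12,6-olide
Conditions: TBAF, AcOH (1:1), THF, 0 °C to rt
Reagents that add atoms: none
Why: Fluoride-induced Si–O cleavage buffered with acetic acid keeps the medium non-basic, so Payne rearrangement, O8-to-O14 acyl migration and conjugate addition to the methylene lactone should not compete.

## Compound list

1 | nerol, (2Z)-3,7-dimethylocta-2,6-dien-1-ol | CC(C)=CCC/C(C)=C\CO | starting material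
2 | neryl TBS ether | CC(C)=CCC/C(C)=C\CO[Si](C)(C)C(C)(C)C | intermediate
3 | 6,7-epoxyneryl TBS ether (racemic oxirane) | CC1(C)OC1CC/C(C)=C\CO[Si](C)(C)C(C)(C)C | intermediate
4 | 6,7-diol of neryl TBS ether (not isolated) | CC(C)(O)C(O)CC/C(C)=C\CO[Si](C)(C)C(C)(C)C | intermediate
5 | (4Z)-6-[(tert-butyldimethylsilyl)oxy]-4-methylhex-4-enal | O=CCC/C(C)=C\CO[Si](C)(C)C(C)(C)C | intermediate
6 | 3-[(4-methoxybenzyl)oxy]propan-1-ol | COc1ccc(COCCCO)cc1 | starting material
7 | 1-[(3-iodopropoxy)methyl]-4-methoxybenzene | COc1ccc(COCCCI)cc1 | intermediate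
8 | {3-[(4-methoxybenzyl)oxy]propyl}triphenylphosphonium iodide | COc1ccc(COCCC[P+](c2ccccc2)(c2ccccc2)c2ccccc2)cc1.[I-] | intermediate
9 | {3-[(4-methoxybenzyl)oxy]propylidene}triphenylphosphorane (not isolated) | COc1ccc(COCCC=P(c2ccccc2)(c2ccccc2)c2ccccc2)cc1 | intermediate
10 | betaine from 5 and 9 (lithium-complexed, not isolated) | COc1ccc(COCCC(C([O-])CC/C(C)=C\CO[Si](C)(C)C(C)(C)C)[P+](c2ccccc2)(c2ccccc2)c2ccccc2)cc1 | intermediate
11 | lithium β-oxido ylide (not isolated) | COc1ccc(COCCC(C([O-])CC/C(C)=C\CO[Si](C)(C)C(C)(C)C)=P(c2ccccc2)(c2ccccc2)c2ccccc2)cc1.[Li+] | intermediate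
12 | (2Z,6Z)-8-[(tert-butyldimethylsilyl)oxy]-2-{2-[(4-methoxybenzyl)oxy]ethyl}-6-methylocta-2,6-dien-1-ol | OC/C(CCOCc1ccc(OC)cc1)=C\CC/C(C)=C\CO[Si](C)(C)C(C)(C)C | intermediate
13 | (2S,3R)-epoxy alcohol | CC(C)(C)[Si](C)(C)OC/C=C(/C)CC[C@H]1O[C@]1(CO)CCOCc1ccc(OC)cc1 | intermediate
14 | O14-TBDPS ether of 13 | CC(C)(C)[Si](C)(C)OC/C=C(/C)CC[C@H]1O[C@]1(CO[Si](c1ccccc1)(c1ccccc1)C(C)(C)C)CCOCc1ccc(OC)cc1 | intermediate
15 | Z-allylic alcohol (free C6–OH) | OC/C=C(/C)CC[C@H]1O[C@]1(CO[Si](c1ccccc1)(c1ccccc1)C(C)(C)C)CCOCc1ccc(OC)cc1 | intermediate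
16 | Z-enal | O=C/C=C(/C)CC[C@H]1O[C@]1(CO[Si](c1ccccc1)(c1ccccc1)C(C)(C)C)CCOCc1ccc(OC)cc1 | intermediate
17 | hex-1-yne | C#CCCCC | starting material
18 | dicyclohexyl[(1E)-hex-1-en-1-yl]borane (not isolated) | CCCC/C=C/B(C1CCCCC1)C1CCCCC1 | intermediate
19 | ethyl[(1E)-hex-1-en-1-yl]zinc (not isolated) | CCCC/C=C/[Zn]CC | intermediate
20 | ethylzinc alkoxide of 21 (not isolated) | CCCC/C=C/[C@H](O[Zn]CC)/C=C(/C)CC[C@H]1O[C@]1(CO[Si](c1ccccc1)(c1ccccc1)C(C)(C)C)CCOCc1ccc(OC)cc1 | intermediate
21 | (5E,7S,8Z)-bis-allylic alcohol | CCCC/C=C/[C@H](O)/C=C(/C)CC[C@H]1O[C@]1(CO[Si](c1ccccc1)(c1ccccc1)C(C)(C)C)CCOCc1ccc(OC)cc1 | intermediate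
22 | 2-(bromomethyl)acrylic acid | C=C(CBr)C(=O)O | starting material
23 | 2-(bromomethyl)acrylate of 21 | CCCC/C=C/[C@H](OC(=O)C(=C)CBr)/C=C(/C)CC[C@H]1O[C@]1(CO[Si](c1ccccc1)(c1ccccc1)C(C)(C)C)CCOCc1ccc(OC)cc1 | intermediate
24 | (5R)-3-(bromomethyl)butenolide, PMB ether | BrCC1=C[C@H](OC1=O)/C=C(/C)CC[C@H]1O[C@]1(CO[Si](c1ccccc1)(c1ccccc1)C(C)(C)C)CCOCc1ccc(OC)cc1 | intermediate
25 | (5R)-3-(bromomethyl)butenolide, primary alcohol | BrCC1=C[C@H](OC1=O)/C=C(/C)CC[C@H]1O[C@]1(CO[Si](c1ccccc1)(c1ccccc1)C(C)(C)C)CCO | intermediate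
26 | (5R)-3-(bromomethyl)butenolide, β,γ-epoxy aldehyde | BrCC1=C[C@H](OC1=O)/C=C(/C)CC[C@H]1O[C@]1(CO[Si](c1ccccc1)(c1ccccc1)C(C)(C)C)CC=O | intermediate
27 | allylchromium(III) dichloride from 26 (not isolated) | Cl[Cr](Cl)CC1=C[C@H](OC1=O)/C=C(/C)CC[C@H]1O[C@]1(CO[Si](c1ccccc1)(c1ccccc1)C(C)(C)C)CC=O | intermediate
28 | chromium(III) alkoxide of 29 (not isolated) | C=C1C(=O)O[C@@H]2/C=C(/C)CC[C@H]3O[C@]3(CO[Si](c4ccccc4)(c4ccccc4)C(C)(C)C)C[C@H](O[Cr](Cl)Cl)[C@@H]12 | intermediate
29 | (1R,4Z,6R,7R,8S,10S)-8α-carbinol, O14-TBDPS | C=C1C(=O)O[C@@H]2/C=C(/C)CC[C@H]3O[C@]3(CO[Si](c4ccccc4)(c4ccccc4)C(C)(C)C)C[C@H](O)[C@@H]12 | intermediate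
30 | isobutyric acid | CC(C)C(=O)O | starting material
31 | C8-oxyphosphonium isobutyrate (not isolated) | C=C1C(=O)O[C@@H]2/C=C(/C)CC[C@H]3O[C@]3(CO[Si](c4ccccc4)(c4ccccc4)C(C)(C)C)C[C@H](O[P+](c4ccccc4)(c4ccccc4)c4ccccc4)[C@@H]12.CC(C)C(=O)[O-] | intermediate
32 | O14-TBDPS ether of the target | C=C1C(=O)O[C@@H]2/C=C(/C)CC[C@H]3O[C@]3(CO[Si](c4ccccc4)(c4ccccc4)C(C)(C)C)C[C@@H](OC(=O)C(C)C)[C@@H]12 | intermediate
33 | CNP0247143.1 | C=C1C(=O)O[C@@H]2/C=C(/C)CC[C@H]3O[C@]3(CO)C[C@@H](OC(=O)C(C)C)[C@@H]12 | target

## Step count and risks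

Total step count: 18. Longest linear sequence: 16 steps (from nerol: steps 1–3 and 6–18).

**Step 16.**
- What may go wrong: closure of the ten-membered ring may be slower than intermolecular coupling or protonation of the allylchromium. The chromium salts may also trigger β-elimination of the aldehyde with opening of the oxirane.
- Fallback: it replaces the in situ reductive metalation by a preformed, neutral allyl donor and sets out from 25. Palladium-catalysed borylation of the allylic bromide with bis(pinacolato)diboron would give the pinacol allylboronate F1. Buffered Dess–Martin oxidation would give the boronate aldehyde F2.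
- Return to the route: F2 would be heated in dilute toluene so that an intramolecular allylboration through the same chair gives the cyclic borate F3. Mild aqueous work-up returns to the route at 29.

**Step 17.**
- What may go wrong: the hindered ring carbinol may resist SN2 displacement, so that elimination of the oxyphosphonium group or phosphine addition to the methylene lactone takes over.
- Fallback: it inverts C8 by redox chemistry instead of substitution and sets out from 29. Dess–Martin oxidation would give the 8-ketone F4. Reagent-controlled Corey–Bakshi–Shibata reduction with (S)-Me-CBS and catecholborane (C7 as the large substituent, C9 as the small one) would give the 8β-alcohol F5.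
- Return to the route: acylation of F5 with isobutyric anhydride and DMAP comes back at 32.

**Step 6.**
- What may go wrong: deprotonation of the betaine may be incomplete, or the betaine may revert or equilibrate, with loss of geometric control and poor capture of formaldehyde.
- Fallback: it builds the same alkene by a phosphonate olefination at the ester oxidation level and sets out from 5. Commercial methyl bis(2,2,2-trifluoroethyl)phosphonoacetate would be alkylated with 1-[(2-iodoethoxy)methyl]-4-methoxybenzene (NaH, DMF) to the α-substituted phosphonate F6. Still–Gennari olefination of 5 (KHMDS, 18-crown-6, THF, −78 °C) would give the Z-enoate F7, with the chain cis to the ester.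
- Return to the route: DIBAL-H reduction of F7 comes back at 12.

## Further compounds

F1 | step 16 | pinacol allylboronate, primary alcohol | CC1(C)OB(CC2=C[C@H](OC2=O)/C=C(/C)CC[C@H]3O[C@]3(CO[Si](c4ccccc4)(c4ccccc4)C(C)(C)C)CCO)OC1(C)C
F2 | step 16 | pinacol allylboronate, β,γ-epoxy aldehyde | CC1(C)OB(CC2=C[C@H](OC2=O)/C=C(/C)CC[C@H]3O[C@]3(CO[Si](c4ccccc4)(c4ccccc4)C(C)(C)C)CC=O)OC1(C)C
F3 | step 16 | O8-pinacolboryl derivative of 29 | C=C1C(=O)O[C@@H]2/C=C(/C)CC[C@H]3O[C@]3(CO[Si](c4ccccc4)(c4ccccc4)C(C)(C)C)C[C@H](OB4OC(C)(C)C(C)(C)O4)[C@@H]12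
F4 | step 17 | 8-ketone, O14-TBDPS | C=C1C(=O)O[C@@H]2/C=C(/C)CC[C@H]3O[C@]3(CO[Si](c4ccccc4)(c4ccccc4)C(C)(C)C)CC(=O)[C@@H]12
F5 | step 17 | (8R)-8β-alcohol, O14-TBDPS | C=C1C(=O)O[C@@H]2/C=C(/C)CC[C@H]3O[C@]3(CO[Si](c4ccccc4)(c4ccccc4)C(C)(C)C)C[C@@H](O)[C@@H]12
F6 | step 6 | methyl 2-[bis(2,2,2-trifluoroethoxy)phosphoryl]-4-[(4-methoxybenzyl)oxy]butanoate | COC(=O)C(CCOCc1ccc(OC)cc1)P(=O)(OCC(F)(F)F)OCC(F)(F)F
F7 | step 6 | methyl (2Z,6Z)-8-[(tert-butyldimethylsilyl)oxy]-2-{2-[(4-methoxybenzyl)oxy]ethyl}-6-methylocta-2,6-dienoate | COC(=O)/C(CCOCc1ccc(OC)cc1)=C\CC/C(C)=C\CO[Si](C)(C)C(C)(C)C
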